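**Retrosynthetic overview**

- The route rests on ring C, a benzene ring with OH on C1, the ether oxygen to ring B on C2 and the CH2CH2 tether to ring D on C4. This pattern maps onto a 4-alkylcyclohex-2-enone: the C1 carbonyl becomes the phenol OH and C2 receives the ring B oxygen.
- Last disconnections: three O-methyl groups (BBr3), then dearomatisation of ring C to a 2-aryloxy-4-alkylcyclohex-2-enone, then the C2–O bond, leading back to a 2,3-epoxycyclohexanone and the ring A–B phenol.
- The epoxy ketone comes from a 4-alkylcyclohexenone, itself made by enamine Michael addition of 4-(2,3-dimethoxyphenyl)butanal to methyl vinyl ketone and aldol closure. The aldehyde comes from 2,3-dimethoxybenzaldehyde by Wittig homologation.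
- The ring A–B phenol comes from a Horner–Wadsworth–Emmons stilbene synthesis followed by hydrogenation with loss of the benzyl group.
- Ring order: rings A, B and D are bought as arenes. Ring C is the only ring built (aldol closure, steps 4–6); it is epoxidised, joined to ring B through oxygen and aromatised last.

Key step: step 10

Remark: the target has no stereocentre, so ring C intermediates are carried as racemates or diastereomer mixtures and the alkene of 4 as a Z/E mixture. Ring C is numbered throughout with C1 as the carbonyl/OH carbon, C2 as the oxygen-bearing carbon and C4 as the chain-bearing carbon.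

**Route**

Step 1
Reactants: 1 2,3-dimethoxybenzaldehyde; 2 [2-(1,3-dioxolan-2-yl)ethyl]triphenylphosphonium bromide
Product: 4 2-[3-(2,3-dimethoxyphenyl)prop-2-en-1-yl]-1,3-dioxolane (mainly Z), via phosphorus ylide 3 (not isolated)
Conditions: 2, KOtBu, THF, 0 °C; then 1, 0 °C to rt
Reagents that add atoms: none
Why: Wittig olefination of the aryl aldehyde by the non-stabilised ylide 3 should give the alkene as a mainly Z mixture, whose geometry does not matter because step 2 saturates it.

Step 2
Reactants: 4 2-[3-(2,3-dimethoxyphenyl)prop-2-en-1-yl]-1,3-dioxolane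
Product: 5 2-[3-(2,3-dimethoxyphenyl)propyl]-1,3-dioxolane
Conditions: H2 (1 atm), 10% Pd/C, EtOAc, rt
Reagents that add atoms: none
Why: Catalytic hydrogenation saturates the styrene-type alkene under neutral conditions that leave the dioxolane and the aryl methyl ethers untouched.

Step 3
Reactants: 5 2-[3-(2,3-dimethoxyphenyl)propyl]-1,3-dioxolane
Product: 6 4-(2,3-dimethoxyphenyl)butanal
Conditions: 2 M HCl (aq), THF, rt
Reagents that add atoms: water, O
Why: Acid-catalysed acetal hydrolysis frees the aldehyde, and the aryl methyl ethers are inert to dilute aqueous acid.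

Step 4
Reactants: 6 4-(2,3-dimethoxyphenyl)butanal
Product: 7 1-[(E)-4-(2,3-dimethoxyphenyl)but-1-en-1-yl]pyrrolidine
Conditions: pyrrolidine, 4 Å molecular sieves, toluene, 0 °C to rt; filtered, concentrated, used crude
Reagents that add atoms: pyrrolidine, C1CCNC1
Why: Enamine formation by condensation of the aldehyde with the secondary amine, driven by removal of water, should give the E enamine that makes the aldehyde alpha carbon nucleophilic.

Step 5
Reactants: 7 1-[(E)-4-(2,3-dimethoxyphenyl)but-1-en-1-yl]pyrrolidine; 8 methyl vinyl ketone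
Product: 10 2-[2-(2,3-dimethoxyphenyl)ethyl]-5-oxohexanal (racemic), via adduct enamine 9 (not isolated)
Conditions: 8, MeCN, 0 °C to rt; then AcOH/NaOAc/H2O, rt
Reagents that add atoms: water, O
Why: Stork enamine Michael addition joins the enamine beta carbon to the enone terminus; the more hindered adduct enamine 9 resists a second addition, and buffered hydrolysis releases the keto aldehyde with its new stereocentre racemic.

Step 6
Reactants: 10 2-[2-(2,3-dimethoxyphenyl)ethyl]-5-oxohexanal
Product: 12 4-[2-(2,3-dimethoxyphenyl)ethyl]cyclohex-2-en-1-one (racemic), via aldol 11 (not isolated)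
Conditions: KOH (aq), n-Bu4NOH (cat.), THF/Et2O, reflux
Reagents that add atoms: none
Why: Intramolecular aldol condensation closes ring C in a 6-(enolendo)-exo-trig mode, the methyl ketone enolate attacking the aldehyde (the only combination that gives a six-membered ring), and E1cB dehydration of 11 gives the enone.

Step 7
Reactants: 12 4-[2-(2,3-dimethoxyphenyl)ethyl]cyclohex-2-en-1-one
Product: 13 5-[2-(2,3-dimethoxyphenyl)ethyl]-7-oxabicyclo[4.1.0]heptan-2-one (racemic, diastereomer mixture)
Conditions: 30% H2O2, NaOH (aq, cat.), MeOH, 0 °C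
Reagents that add atoms: hydrogen peroxide, OO
Why: Weitz–Scheffer nucleophilic epoxidation (hydroperoxide conjugate addition, then enolate closure on oxygen) acts only on the electron-poor enone and spares the electron-rich arene; attack anti to the C4 chain should favour the trans epoxide, but either diastereomer serves.

Step 8
Reactants: 14 diethyl (3-methoxybenzyl)phosphonate; 15 4-(benzyloxy)benzaldehyde
Product: 17 (E)-1-(benzyloxy)-4-[2-(3-methoxyphenyl)ethenyl]benzene, via phosphonate carbanion 16 (not isolated)
Conditions: 14, KOtBu, THF, 0 °C; then 15, 0 °C to rt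
Reagents that add atoms: none
Why: Horner–Wadsworth–Emmons olefination of the aryl aldehyde by the benzylic phosphonate carbanion should give the E stilbene, with the benzyl ether stable to the base.

Step 9
Reactants: 17 (E)-1-(benzyloxy)-4-[2-(3-methoxyphenyl)ethenyl]benzene
Product: 19 4-[2-(3-methoxyphenyl)ethyl]phenol, via benzyl ether bibenzyl 18 (not isolated)
Conditions: H2 (1 atm), 10% Pd/C, EtOAc/EtOH, rt
Reagents that add atoms: none
Why: Hydrogenation over palladium on carbon first saturates the stilbene alkene and then cleaves the benzylic C–O bond by hydrogenolysis, so the bridge and the free phenol arise in one operation.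

Step 10
Reactants: 13 5-[2-(2,3-dimethoxyphenyl)ethyl]-7-oxabicyclo[4.1.0]heptan-2-one; 19 4-[2-(3-methoxyphenyl)ethyl]phenol
Product: 22 4-[2-(2,3-dimethoxyphenyl)ethyl]-2-{4-[2-(3-methoxyphenyl)ethyl]phenoxy}cyclohex-2-en-1-one (racemic), via potassium phenoxide 20 (not isolated), via hydroxy ketone 21 (not isolated)
Conditions: KH (0.2 equiv), DMPU, THF, reflux
Reagents that add atoms: none
Why: KH turns part of 19 into phenoxide 20, whose oxygen attacks the epoxide at C2 in an SN2 step as the C2–O epoxide bond breaks, leaving an alkoxide at C3 and, after proton transfer, the 3-hydroxy-2-aryloxy ketone 21. The C2 hydrogen of 21 is acidified by both the ketone and the aryloxy group, so E1cB loss of hydroxide forms the C2=C3 double bond, and the hydroxide deprotonates further 19, which is why a substoichiometric amount of base suffices. The closest known reaction type is the opening of 2,3-epoxycyclohexanones at the alpha carbon by phenoxides, thiolates or amines to give 2-heteroatom-substituted cyclohex-2-enones. No ring is closed; the step only joins the ring A–B phenol to the future ring C through oxygen. The stereocentres at C2 and C3 of 21 are transient and vanish on dehydration, so the diastereomer composition of 13 is irrelevant, and C4 stays racemic until aromatisation. The selectivity needed is attack at C2 rather than C3: C2 is activated by the adjacent carbonyl much like the carbon of an alpha-halo ketone, C3 is shielded by the neighbouring C4 chain, and DMPU loosens the potassium phenoxide ion pair so that substitution outruns enolisation of the epoxy ketone.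

Step 11
Reactants: 22 4-[2-(2,3-dimethoxyphenyl)ethyl]-2-{4-[2-(3-methoxyphenyl)ethyl]phenoxy}cyclohex-2-en-1-one
Product: 24 4-[2-(2,3-dimethoxyphenyl)ethyl]-2-{4-[2-(3-methoxyphenyl)ethyl]phenoxy}-6-(phenylselanyl)cyclohex-2-en-1-one (diastereomer mixture), via lithium dienolate 23 (not isolated)
Conditions: LiN(iPr)2 (LDA), THF, −78 °C; then PhSeCl, −78 °C
Reagents that add atoms: benzeneselenenyl chloride, Cl[Se]c1ccccc1
Why: Kinetic deprotonation at C6, the only alpha carbon that bears hydrogen, gives the cross-conjugated dienolate, which is selenenylated at carbon (enolate alpha-selenenylation); the new C6 stereocentre forms as a mixture and is removed in step 12.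

Step 12
Reactants: 24 4-[2-(2,3-dimethoxyphenyl)ethyl]-2-{4-[2-(3-methoxyphenyl)ethyl]phenoxy}-6-(phenylselanyl)cyclohex-2-en-1-one
Product: 27 4-[2-(2,3-dimethoxyphenyl)ethyl]-2-{4-[2-(3-methoxyphenyl)ethyl]phenoxy}phenol, via selenoxide 25 (not isolated), via dienone 26 (not isolated)
Conditions: 30% H2O2 (excess), pyridine, CH2Cl2, 0 °C to rt
Reagents that add atoms: none
Why: Oxidation to the selenoxide and syn selenoxide elimination toward C5 gives the cyclohexa-2,5-dienone 26, whose C4 hydrogen allows base-assisted tautomerisation to the phenol, driven by aromatisation of ring C.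

Step 13
Reactants: 27 4-[2-(2,3-dimethoxyphenyl)ethyl]-2-{4-[2-(3-methoxyphenyl)ethyl]phenoxy}phenol
Product: 28 3-[2-(4-hydroxy-3-{4-[2-(3-hydroxyphenyl)ethyl]phenoxy}phenyl)ethyl]benzene-1,2-diol (CNP0185459.0)
Conditions: BBr3 (excess), CH2Cl2, −78 °C to rt; then H2O
Reagents that add atoms: none
Why: Lewis-acid cleavage of aryl methyl ethers: BBr3 coordinates each methoxy oxygen and bromide attacks the methyl carbon in an SN2 step, whereas the diaryl ether offers no alkyl carbon for bromide to attack and should survive.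

**Compound list**

1 | 2,3-dimethoxybenzaldehyde | COc1cccc(C=O)c1OC | starting material
2 | [2-(1,3-dioxolan-2-yl)ethyl]triphenylphosphonium bromide | [Br-].C1COC(CC[P+](c2ccccc2)(c2ccccc2)c2ccccc2)O1 | starting material
3 | [2-(1,3-dioxolan-2-yl)ethylidene]triphenylphosphorane (ylide) | C1COC(CC=P(c2ccccc2)(c2ccccc2)c2ccccc2)O1 | intermediate
4 | 2-[3-(2,3-dimethoxyphenyl)prop-2-en-1-yl]-1,3-dioxolane (Z isomer drawn, Z/E mixture accepted) | COc1cccc(/C=C\CC2OCCO2)c1OC | intermediate
5 | 2-[3-(2,3-dimethoxyphenyl)propyl]-1,3-dioxolane | COc1cccc(CCCC2OCCO2)c1OC | intermediate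
6 | 4-(2,3-dimethoxyphenyl)butanal | COc1cccc(CCCC=O)c1OC | intermediate
7 | 1-[(E)-4-(2,3-dimethoxyphenyl)but-1-en-1-yl]pyrrolidine | COc1cccc(CC/C=C/N2CCCC2)c1OC | intermediate
8 | methyl vinyl ketone (but-3-en-2-one) | CC(=O)C=C | starting material
9 | 5-[2-(2,3-dimethoxyphenyl)ethyl]-6-(pyrrolidin-1-yl)hex-5-en-2-one (adduct enamine) | COc1cccc(CCC(=CN2CCCC2)CCC(C)=O)c1OC | intermediate
10 | 2-[2-(2,3-dimethoxyphenyl)ethyl]-5-oxohexanal (racemic) | COc1cccc(CCC(C=O)CCC(C)=O)c1OC | intermediate
11 | 4-[2-(2,3-dimethoxyphenyl)ethyl]-3-hydroxycyclohexan-1-one (diastereomer mixture) | COc1cccc(CCC2CCC(=O)CC2O)c1OC | intermediate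
12 | 4-[2-(2,3-dimethoxyphenyl)ethyl]cyclohex-2-en-1-one (racemic) | COc1cccc(CCC2CCC(=O)C=C2)c1OC | intermediate
13 | 5-[2-(2,3-dimethoxyphenyl)ethyl]-7-oxabicyclo[4.1.0]heptan-2-one (racemic, diastereomer mixture) | COc1cccc(CCC2CCC(=O)C3OC23)c1OC | intermediate
14 | diethyl (3-methoxybenzyl)phosphonate | CCOP(=O)(Cc1cccc(OC)c1)OCC | starting material
15 | 4-(benzyloxy)benzaldehyde | O=Cc1ccc(OCc2ccccc2)cc1 | starting material
16 | potassium salt of the carbanion of diethyl (3-methoxybenzyl)phosphonate | CCOP(=O)([CH-]c1cccc(OC)c1)OCC.[K+] | intermediate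
17 | (E)-1-(benzyloxy)-4-[2-(3-methoxyphenyl)ethenyl]benzene | COc1cccc(/C=C/c2ccc(OCc3ccccc3)cc2)c1 | intermediate
18 | 1-(benzyloxy)-4-[2-(3-methoxyphenyl)ethyl]benzene | COc1cccc(CCc2ccc(OCc3ccccc3)cc2)c1 | intermediate
19 | 4-[2-(3-methoxyphenyl)ethyl]phenol | COc1cccc(CCc2ccc(O)cc2)c1 | intermediate
20 | potassium 4-[2-(3-methoxyphenyl)ethyl]phenolate | COc1cccc(CCc2ccc([O-])cc2)c1.[K+] | intermediate
21 | 4-[2-(2,3-dimethoxyphenyl)ethyl]-3-hydroxy-2-{4-[2-(3-methoxyphenyl)ethyl]phenoxy}cyclohexan-1-one (diastereomer mixture) | COc1cccc(CCc2ccc(OC3C(O)C(CCc4cccc(OC)c4OC)CCC3=O)cc2)c1 | intermediate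
22 | 4-[2-(2,3-dimethoxyphenyl)ethyl]-2-{4-[2-(3-methoxyphenyl)ethyl]phenoxy}cyclohex-2-en-1-one (racemic) | COc1cccc(CCc2ccc(OC3=CC(CCc4cccc(OC)c4OC)CCC3=O)cc2)c1 | intermediate
23 | lithium cross-conjugated dienolate of 22 | [Li+].[O-]C1=CCC(CCc2cccc(OC)c2OC)C=C1Oc1ccc(CCc2cccc(OC)c2)cc1 | intermediate
24 | 4-[2-(2,3-dimethoxyphenyl)ethyl]-2-{4-[2-(3-methoxyphenyl)ethyl]phenoxy}-6-(phenylselanyl)cyclohex-2-en-1-one (diastereomer mixture) | COc1cccc(CCc2ccc(OC3=CC(CCc4cccc(OC)c4OC)CC([Se]c4ccccc4)C3=O)cc2)c1 | intermediate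
25 | 6-(benzeneseleninyl)-4-[2-(2,3-dimethoxyphenyl)ethyl]-2-{4-[2-(3-methoxyphenyl)ethyl]phenoxy}cyclohex-2-en-1-one (diastereomer mixture) | COc1cccc(CCc2ccc(OC3=CC(CCc4cccc(OC)c4OC)CC([Se](=O)c4ccccc4)C3=O)cc2)c1 | intermediate
26 | 4-[2-(2,3-dimethoxyphenyl)ethyl]-2-{4-[2-(3-methoxyphenyl)ethyl]phenoxy}cyclohexa-2,5-dien-1-one (racemic) | COc1cccc(CCc2ccc(OC3=CC(CCc4cccc(OC)c4OC)C=CC3=O)cc2)c1 | intermediate
27 | 4-[2-(2,3-dimethoxyphenyl)ethyl]-2-{4-[2-(3-methoxyphenyl)ethyl]phenoxy}phenol | COc1cccc(CCc2ccc(Oc3cc(CCc4cccc(OC)c4OC)ccc3O)cc2)c1 | intermediate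
28 | 3-[2-(4-hydroxy-3-{4-[2-(3-hydroxyphenyl)ethyl]phenoxy}phenyl)ethyl]benzene-1,2-diol (CNP0185459.0) | Oc1cccc(CCc2ccc(Oc3cc(CCc4cccc(O)c4O)ccc3O)cc2)c1 | target

**Step count and risks**

Total step count: 13. Longest linear sequence: 11 steps (steps 1–7 and 10–13); the ring A–B branch (steps 8 and 9) joins at step 10.

Steps most likely to fail:

1. Step 10. The base may isomerise the epoxy ketone to the 1,2-dione or enolise and oligomerise it faster than the phenoxide substitutes at C2, or part of the attack may go to C3. The fallback sets out from 12 and comes back at 27, bypassing 22 and 24, and keeps the same C1/C2/C4 mapping of ring C.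
   - The enone 12 is hydrogenated (H2, 10% Pd/C, EtOAc) to the symmetric ketone 4-[2-(2,3-dimethoxyphenyl)ethyl]cyclohexan-1-one F1.
   - F1 is brominated at an alpha carbon with phenyltrimethylammonium tribromide in THF at 0 °C, a reagent chosen to spare the dimethoxyarene, to give 2-bromo-4-[2-(2,3-dimethoxyphenyl)ethyl]cyclohexan-1-one F2. The two alpha carbons are equivalent, so there is no regiochemical issue.
   - The bromide is displaced by phenol 19 with K2CO3 in acetone (through phenoxide 20, substitution at an alpha-halo ketone) to give 4-[2-(2,3-dimethoxyphenyl)ethyl]-2-{4-[2-(3-methoxyphenyl)ethyl]phenoxy}cyclohexan-1-one F3.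
   - F3 is aromatised by aerobic dehydrogenation with Pd(OCOCF3)2 (divalent palladium), 2-(dimethylamino)pyridine and TsOH under O2 in DMSO at 80 °C to give 27.

2. Step 11. Enolisation may lack regiocontrol (gamma deprotonation at C4 giving the extended dienolate), C6 may be selenenylated twice, or the electron-rich product may be oxidised during the peroxide treatment of step 12. The fallback sets out from 22 and comes back at 27 in one operation: aerobic dehydrogenation with Pd(OCOCF3)2 (divalent palladium), 2-(dimethylamino)pyridine and TsOH under O2 in DMSO at 80 °C. A palladium enolate at C6 should undergo beta-hydride elimination from C5, and the resulting dienone tautomerises to the phenol. No new compound is isolated on this path.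

3. Step 5. The unbranched aldehyde enamine may self-condense, add twice to the enone, or the enone may polymerise. The fallback sets out from 6 and comes back at 10 by alkylation in place of conjugate addition.
   - Aldehyde 6 is condensed with cyclohexylamine (MgSO4, CH2Cl2) to N-cyclohexyl-4-(2,3-dimethoxyphenyl)butan-1-imine F4.
   - F4 is deprotonated with LiN(iPr)2 in THF at −78 °C to the lithium azaenolate of this imine F5.
   - F5 is alkylated with 2-(2-iodoethyl)-2-methyl-1,3-dioxolane to give N-cyclohexyl-2-[2-(2,3-dimethoxyphenyl)ethyl]-4-(2-methyl-1,3-dioxolan-2-yl)butan-1-imine F6.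
   - Aqueous oxalic acid in THF hydrolyses the imine and the ketal of F6 to give 10.

**Further compounds**

F1 | step 10 | 4-[2-(2,3-dimethoxyphenyl)ethyl]cyclohexan-1-one | COc1cccc(CCC2CCC(=O)CC2)c1OC
F2 | step 10 | 2-bromo-4-[2-(2,3-dimethoxyphenyl)ethyl]cyclohexan-1-one (diastereomer mixture) | COc1cccc(CCC2CCC(=O)C(Br)C2)c1OC
F3 | step 10 | 4-[2-(2,3-dimethoxyphenyl)ethyl]-2-{4-[2-(3-methoxyphenyl)ethyl]phenoxy}cyclohexan-1-one (diastereomer mixture) | COc1cccc(CCc2ccc(OC3CC(CCc4cccc(OC)c4OC)CCC3=O)cc2)c1
F0 | step 11 | none | none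
F4 | step 5 | N-cyclohexyl-4-(2,3-dimethoxyphenyl)butan-1-imine | COc1cccc(CCCC=NC2CCCCC2)c1OC
F5 | step 5 | lithium azaenolate of N-cyclohexyl-4-(2,3-dimethoxyphenyl)butan-1-imine | COc1cccc(CCC=C[N-]C2CCCCC2)c1OC.[Li+]
F6 | step 5 | N-cyclohexyl-2-[2-(2,3-dimethoxyphenyl)ethyl]-4-(2-methyl-1,3-dioxolan-2-yl)butan-1-imine (racemic) | COc1cccc(CCC(C=NC2CCCCC2)CCC2(C)OCCO2)c1OC
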